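**Retrosynthetic overview**
1. Target ⇒ global desilylation; the C11 CH2OH comes from a C4–H enol ether (Vilsmeier–Haack formylation, then Luche reduction); the C1 ester comes from acylation of a lactol with (S)-3-methylpentanoic acid.
2. Pyran ring (formed second) ⇒ cis-fused enol δ-lactone closed between the C9 carboxyl and a C5 CH2CHO arm; lactone → lactol by chemoselective hydride.
3. Ring A (formed first) ⇒ C7–C8 bond by a carbene-generated acyl anion (Breslow intermediate) adding to the C8 ketone (intramolecular crossed benzoin); the C7 OH is then set by hydroxyl-directed reduction.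
4. The keto aldehyde ⇒ C5–C9 bond by iminium-catalysed Michael addition of a 4-(coumaroyloxy)acetoacetate to (2E)-5,5-diethoxypent-2-enal, run in the same pot as the benzoin.
5. Building blocks: p-coumaric acid, tert-butyl 4-chloroacetoacetate, 3-butenal diethyl acetal, crotonaldehyde, (S)-3-methylpentanoic acid.

Assumption: 2, 4 and 15 are taken as catalogue chemicals; the triazolium in step 3 is used as the enantiomer that gives the C8 (S)-carbinol; iridoid numbering (C1, C3–C11) is used in the explanations.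

**Step 1**
Reactants: 1 p-coumaric acid; 2 tert-butyl 4-chloro-3-oxobutanoate
Product: 3 tert-butyl 4-(p-coumaroyloxy)-3-oxobutanoate
Conditions: KHCO3 (1.1 equiv), NaI (10 mol %), DMF, 23 °C
Reagents that add atoms: none
Why: SN2 displacement of the activated α-chloro ketone chloride by the carboxylate (iodide-assisted), with bicarbonate strong enough to deprotonate only the carboxylic acid so that the phenol and the β-keto ester stay untouched.

**Step 2**
Reactants: 4 4,4-diethoxybut-1-ene; 5 (2E)-but-2-enal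
Product: 6 (2E)-5,5-diethoxypent-2-enal
Conditions: second-generation Hoveyda–Grubbs catalyst RuCl2(H2IMes)(=CH-C6H4-2-OiPr) (2 mol %), 5 (3 equiv), CH2Cl2, 40 °C
Reagents that add atoms: none
Why: Olefin cross-metathesis of a terminal alkene with an excess of an electron-poor enal gives the E-enal with loss of propene, and the acetal is inert to the ruthenium carbene.

**Step 3**
Reactants: 3 tert-butyl 4-(p-coumaroyloxy)-3-oxobutanoate; 6 (2E)-5,5-diethoxypent-2-enal
Product: 8 all-cis α-hydroxy cyclopentanone (C5 chain; C9 ester; C8 OH on one face), via Michael adduct 7 (not isolated)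
Conditions: (S)-2-[diphenyl(trimethylsilyloxy)methyl]pyrrolidine (20 mol %), cis-2-(pentafluorophenyl)-5a,10b-dihydro-4H,6H-indeno[2,1-b][1,2,4]triazolo[4,3-d][1,4]oxazin-2-ium tetrafluoroborate (10 mol %, the enantiomer that gives the C8 (S)-carbinol), NaOAc (20 mol %), CHCl3, 23 °C
Reagents that add atoms: none
Why: Iminium-catalysed Michael addition sets C5 (the keto ester attacks the E-iminium ion anti to the diphenyl(silyloxy)methyl group), after which the carbene turns the freed aldehyde into a Breslow acyl anion that closes ring A by a 5-exo crossed benzoin onto the activated C8 ketone, the chiral triazolium choosing the ketone face (OH syn to the C5 chain) while the epimerizable C9 settles with its ester anti to the new CH2O group (secondary amine/carbene Michael–crossed benzoin cascade).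

**Step 4**
Reactants: 8 all-cis α-hydroxy cyclopentanone
Product: 9 trans-7,8-diol
Conditions: Me4NBH(OAc)3 (5 equiv), MeCN/AcOH (1:1), −30 °C
Reagents that add atoms: none
Why: Evans–Saksena hydroxyl-directed reduction, in which the tertiary C8 OH binds boron and delivers hydride to its own face of the C7 ketone to give the trans diol, while esters, acetal and phenol are inert to the triacetoxyborohydride.

**Step 5**
Reactants: 9 trans-7,8-diol
Product: 11 aryl TBS bis-TES ether, via aryl TBS ether 10 (not isolated)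
Conditions: TBSCl (1.05 equiv), imidazole, CH2Cl2, 0 °C; then 2,6-lutidine, TESOTf (2.6 equiv), −78 → −30 °C
Reagents that add atoms: tert-butyldimethylsilyl chloride (CC(C)(C)[Si](C)(C)Cl); triethylsilyl trifluoromethanesulfonate (CC[Si](CC)(CC)OS(=O)(=O)C(F)(F)F)
Why: Chemoselective silylation, the phenol reacting first with the silyl chloride and the hindered secondary and tertiary alcohols then with the silyl triflate at a temperature too low to activate the acetal, with no stereocentre touched.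

**Step 6**
Reactants: 11 aryl TBS bis-TES ether
Product: 13 cis-fused enol δ-lactone, via aldehyde acid 12 (not isolated)
Conditions: TMSOTf (5 equiv), 2,6-lutidine (7 equiv), CH2Cl2, 0 → 23 °C; H2O; then (CF3CO)2O, pyridine, CH2Cl2, 0 → 23 °C
Reagents that add atoms: water (O)
Why: The silyl triflate/lutidine pair cleaves the tert-butyl ester to a silyl ester and converts the diethyl acetal into a lutidinium adduct that water hydrolyses to the aldehyde without protic acid (silyl ethers survive), and trifluoroacetylation of the resulting pseudo-acid with loss of trifluoroacetate closes the enol lactone between the cis C9 carboxyl and C5 arm (dehydrative enol lactonization).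

**Step 7**
Reactants: 13 cis-fused enol δ-lactone
Product: 14 lactol
Conditions: NaBH4 (1 equiv), THF/i-PrOH, −20 °C
Reagents that add atoms: none
Why: The enol lactone is an activated ester that borohydride reduces while the conjugated alkyl coumarate is inert, and reclosure to the cyclic hemiacetal protects against over-reduction and lets C1 equilibrate to the anomer with OH trans to C8 (chemoselective lactone-to-lactol reduction, the nepetalactone-to-nepetalactol type).

**Step 8**
Reactants: 14 lactol; 15 (3S)-3-methylpentanoic acid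
Product: 16 C1 (S)-3-methylpentanoate
Conditions: DCC, DMAP (cat.), CH2Cl2, 0 °C
Reagents that add atoms: none
Why: Steglich esterification of the anomeric hydroxyl, the only free OH, which is acylated on the convex face trans to the C8 quaternary centre to give the (1R) acyloxy acetal.

**Step 9**
Reactants: 16 C1 (S)-3-methylpentanoate
Product: 18 C4 aldehyde, via iminium chloride 17 (not isolated)
Conditions: (chloromethylene)dimethyliminium chloride (1.5 equiv), DMF/CH2Cl2, 0 → 23 °C; then aq NaOAc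
Reagents that add atoms: (chloromethylene)dimethyliminium chloride (ClC=[N+](C)C.[Cl-]); water (O)
Why: Vilsmeier–Haack formylation, the enol ether attacking the chloroiminium ion through its nucleophilic β-carbon C4 and the vinylogous iminium salt being hydrolysed to the push–pull aldehyde, a reaction known to tolerate a C1 acyloxy acetal in iridoid lactol esters.

**Step 10**
Reactants: 18 C4 aldehyde
Product: 19 C11 alcohol
Conditions: NaBH4, CeCl3·7H2O, MeOH/THF, −40 °C
Reagents that add atoms: none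
Why: Luche 1,2-reduction of the vinylogous formyl group, with esters, acyloxy acetal and silyl ethers inert at this temperature and no new stereocentre formed.

**Step 11**
Reactants: 19 C11 alcohol
Product: 20 target CNP0241834.3
Conditions: HF·pyridine, pyridine, THF, 0 → 23 °C
Reagents that add atoms: none
Why: Buffered fluoride desilylation removes the aryl TBS and both TES ethers through Si–F bond formation, acidic enough to prevent acyl migration and buffered enough not to ionize the enol ether or let the C8 OH add to C3.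

**Compound list**
1 | (2E)-3-(4-hydroxyphenyl)prop-2-enoic acid (p-coumaric acid) | OC(=O)/C=C/c1ccc(O)cc1 | starting material
2 | tert-butyl 4-chloro-3-oxobutanoate | CC(C)(C)OC(=O)CC(=O)CCl | starting material
3 | tert-butyl 4-{[(2E)-3-(4-hydroxyphenyl)prop-2-enoyl]oxy}-3-oxobutanoate | CC(C)(C)OC(=O)CC(=O)COC(=O)/C=C/c1ccc(O)cc1 | intermediate
4 | 4,4-diethoxybut-1-ene | C=CCC(OCC)OCC | starting material
5 | (2E)-but-2-enal | C/C=C/C=O | starting material
6 | (2E)-5,5-diethoxypent-2-enal | O=C/C=C/CC(OCC)OCC | intermediate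
7 | tert-butyl (3S)-3-(2,2-diethoxyethyl)-2-({[(2E)-3-(4-hydroxyphenyl)prop-2-enoyl]oxy}acetyl)-5-oxopentanoate (C2 epimers) | O=CC[C@@H](CC(OCC)OCC)C(C(=O)OC(C)(C)C)C(=O)COC(=O)/C=C/c1ccc(O)cc1 | intermediate
8 | tert-butyl (1R,2S,5R)-5-(2,2-diethoxyethyl)-2-hydroxy-2-({[(2E)-3-(4-hydroxyphenyl)prop-2-enoyl]oxy}methyl)-3-oxocyclopentane-1-carboxylate | CCOC(OCC)C[C@@H]1CC(=O)[C@@](O)(COC(=O)/C=C/c2ccc(O)cc2)[C@@H]1C(=O)OC(C)(C)C | intermediate
9 | tert-butyl (1R,2S,3R,5S)-5-(2,2-diethoxyethyl)-2,3-dihydroxy-2-({[(2E)-3-(4-hydroxyphenyl)prop-2-enoyl]oxy}methyl)cyclopentane-1-carboxylate | CCOC(OCC)C[C@@H]1C[C@@H](O)[C@@](O)(COC(=O)/C=C/c2ccc(O)cc2)[C@@H]1C(=O)OC(C)(C)C | intermediate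
10 | tert-butyl (1R,2S,3R,5S)-2-({[(2E)-3-{4-[(tert-butyldimethylsilyl)oxy]phenyl}prop-2-enoyl]oxy}methyl)-5-(2,2-diethoxyethyl)-2,3-dihydroxycyclopentane-1-carboxylate | CCOC(OCC)C[C@@H]1C[C@@H](O)[C@@](O)(COC(=O)/C=C/c2ccc(O[Si](C)(C)C(C)(C)C)cc2)[C@@H]1C(=O)OC(C)(C)C | intermediate
11 | tert-butyl (1R,2S,3R,5S)-2-({[(2E)-3-{4-[(tert-butyldimethylsilyl)oxy]phenyl}prop-2-enoyl]oxy}methyl)-5-(2,2-diethoxyethyl)-2,3-bis[(triethylsilyl)oxy]cyclopentane-1-carboxylate | CCOC(OCC)C[C@@H]1C[C@@H](O[Si](CC)(CC)CC)[C@@](O[Si](CC)(CC)CC)(COC(=O)/C=C/c2ccc(O[Si](C)(C)C(C)(C)C)cc2)[C@@H]1C(=O)OC(C)(C)C | intermediate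
12 | (1R,2S,3R,5S)-2-({[(2E)-3-{4-[(tert-butyldimethylsilyl)oxy]phenyl}prop-2-enoyl]oxy}methyl)-5-(2-oxoethyl)-2,3-bis[(triethylsilyl)oxy]cyclopentane-1-carboxylic acid | O=CC[C@@H]1C[C@@H](O[Si](CC)(CC)CC)[C@@](O[Si](CC)(CC)CC)(COC(=O)/C=C/c2ccc(O[Si](C)(C)C(C)(C)C)cc2)[C@@H]1C(O)=O | intermediate
13 | [(4aS,6R,7S,7aR)-1-oxo-6,7-bis[(triethylsilyl)oxy]-1,4a,5,6,7,7a-hexahydrocyclopenta[c]pyran-7-yl]methyl (2E)-3-{4-[(tert-butyldimethylsilyl)oxy]phenyl}prop-2-enoate | O=C1OC=C[C@@H]2C[C@@H](O[Si](CC)(CC)CC)[C@@](O[Si](CC)(CC)CC)(COC(=O)/C=C/c3ccc(O[Si](C)(C)C(C)(C)C)cc3)[C@H]12 | intermediate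
14 | [(1S,4aS,6R,7S,7aR)-1-hydroxy-6,7-bis[(triethylsilyl)oxy]-1,4a,5,6,7,7a-hexahydrocyclopenta[c]pyran-7-yl]methyl (2E)-3-{4-[(tert-butyldimethylsilyl)oxy]phenyl}prop-2-enoate | O[C@H]1OC=C[C@@H]2C[C@@H](O[Si](CC)(CC)CC)[C@@](O[Si](CC)(CC)CC)(COC(=O)/C=C/c3ccc(O[Si](C)(C)C(C)(C)C)cc3)[C@H]12 | intermediate
15 | (3S)-3-methylpentanoic acid | CC[C@H](C)CC(O)=O | starting material
16 | [(1R,4aS,6R,7S,7aR)-1-{[(3S)-3-methylpentanoyl]oxy}-6,7-bis[(triethylsilyl)oxy]-1,4a,5,6,7,7a-hexahydrocyclopenta[c]pyran-7-yl]methyl (2E)-3-{4-[(tert-butyldimethylsilyl)oxy]phenyl}prop-2-enoate | CC[C@H](C)CC(=O)O[C@H]1OC=C[C@@H]2C[C@@H](O[Si](CC)(CC)CC)[C@@](O[Si](CC)(CC)CC)(COC(=O)/C=C/c3ccc(O[Si](C)(C)C(C)(C)C)cc3)[C@H]12 | intermediate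
17 | [(1R,4aR,6R,7S,7aR)-4-[(dimethyliminio)methyl]-1-{[(3S)-3-methylpentanoyl]oxy}-6,7-bis[(triethylsilyl)oxy]-1,4a,5,6,7,7a-hexahydrocyclopenta[c]pyran-7-yl]methyl (2E)-3-{4-[(tert-butyldimethylsilyl)oxy]phenyl}prop-2-enoate chloride | CC[C@H](C)CC(=O)O[C@H]1OC=C(C=[N+](C)C)[C@@H]2C[C@@H](O[Si](CC)(CC)CC)[C@@](O[Si](CC)(CC)CC)(COC(=O)/C=C/c3ccc(O[Si](C)(C)C(C)(C)C)cc3)[C@H]12.[Cl-] | intermediate
18 | [(1R,4aR,6R,7S,7aR)-4-formyl-1-{[(3S)-3-methylpentanoyl]oxy}-6,7-bis[(triethylsilyl)oxy]-1,4a,5,6,7,7a-hexahydrocyclopenta[c]pyran-7-yl]methyl (2E)-3-{4-[(tert-butyldimethylsilyl)oxy]phenyl}prop-2-enoate | CC[C@H](C)CC(=O)O[C@H]1OC=C(C=O)[C@@H]2C[C@@H](O[Si](CC)(CC)CC)[C@@](O[Si](CC)(CC)CC)(COC(=O)/C=C/c3ccc(O[Si](C)(C)C(C)(C)C)cc3)[C@H]12 | intermediate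
19 | [(1R,4aR,6R,7S,7aR)-4-(hydroxymethyl)-1-{[(3S)-3-methylpentanoyl]oxy}-6,7-bis[(triethylsilyl)oxy]-1,4a,5,6,7,7a-hexahydrocyclopenta[c]pyran-7-yl]methyl (2E)-3-{4-[(tert-butyldimethylsilyl)oxy]phenyl}prop-2-enoate | CC[C@H](C)CC(=O)O[C@H]1OC=C(CO)[C@@H]2C[C@@H](O[Si](CC)(CC)CC)[C@@](O[Si](CC)(CC)CC)(COC(=O)/C=C/c3ccc(O[Si](C)(C)C(C)(C)C)cc3)[C@H]12 | intermediate
20 | [(1R,4aR,6R,7S,7aR)-6,7-dihydroxy-4-(hydroxymethyl)-1-{[(3S)-3-methylpentanoyl]oxy}-1,4a,5,6,7,7a-hexahydrocyclopenta[c]pyran-7-yl]methyl (2E)-3-(4-hydroxyphenyl)prop-2-enoate | CC[C@H](C)CC(=O)O[C@H]1OC=C(CO)[C@@H]2C[C@@H](O)[C@@](O)(COC(=O)/C=C/c3ccc(O)cc3)[C@H]12 | target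

**Totals**
Total step count: 11. Longest linear sequence: 10 steps (steps 1, 3–11; the enal branch, step 2 then 3–11, is equally long).

**Three steps most likely to fail, with fallbacks**

The cascade of step 3 is the weakest point. The chiral carbene must place the C8 OH syn to the C5 chain against the substrate's own preference (ester anti to the chain, CH2O anti to the ester), and the triazolium enantiomer that does so has to be fixed in a first screen. The fallback sets out from 3 and 6 and lets substrate control work for the route instead. The same cascade is run with the antipodal amine, (R)-2-[diphenyl(trimethylsilyloxy)methyl]pyrrolidine, and an achiral triazolium, 2-(pentafluorophenyl)-6,7-dihydro-5H-pyrrolo[2,1-c][1,2,4]triazol-2-ium tetrafluoroborate. This should give the C5-epimeric ketol tert-butyl (1R,2S,5S)-5-(2,2-diethoxyethyl)-2-hydroxy-2-(coumaroyloxymethyl)-3-oxocyclopentane-1-carboxylate F1, in which C8 and C9 already have the correct configuration. Saegusa–Ito dehydrogenation on the only enolizable side (TMSCl, NaI, Et3N, MeCN; then Pd(OAc)2) erases C5 and gives the cyclopentenone tert-butyl (1R,5S)-2-(2,2-diethoxyethyl)-5-hydroxy-5-(coumaroyloxymethyl)-4-oxocyclopent-2-ene-1-carboxylate F2. Conjugate reduction with [(Ph3P)CuH]6 then delivers hydride to C5 anti to the C9 ester, which comes back to the route at 8.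

Step 6 is the second risk. The lutidinium-activated C3 may be captured by the neighbouring C8 silyl ether, and the dehydrative enol lactonization of the pseudo-acid may stall. The fallback sets out from 12 and bypasses the enol lactone and the borohydride step. The acid is coupled with ethanethiol (DCC, DMAP) to the thioester S-ethyl (1R,2S,3R,5S)-2-(aryl-TBS-coumaroyloxymethyl)-5-(2-oxoethyl)-2,3-bis[(triethylsilyl)oxy]cyclopentane-1-carbothioate F3. Fukuyama reduction (Et3SiH, Pd/C, acetone) gives the dialdehyde {(1S,2R,3S,5R)-2-formyl-3-(2-oxoethyl)-1,5-bis[(triethylsilyl)oxy]cyclopentyl}methyl (2E)-3-{4-[(tert-butyldimethylsilyl)oxy]phenyl}prop-2-enoate F4. F4 closes by itself to the cis-fused enol hemiacetal and comes back to the route at 14.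

Step 9 is the third risk. The chloroiminium reagent and the HCl it releases may attack the TES ethers or ionize the C1 acyloxy acetal before C4 is formylated. The fallback sets out from 16 and replaces electrophilic formylation/reduction by halogenation and cross-coupling. Iodination at C4 (N-iodosuccinimide, AgNO3 cat., MeCN) gives the vinyl iodide [(1R,4aR,6R,7S,7aR)-4-iodo-1-{[(3S)-3-methylpentanoyl]oxy}-6,7-bis[(triethylsilyl)oxy]-1,4a,5,6,7,7a-hexahydrocyclopenta[c]pyran-7-yl]methyl (2E)-3-{4-[(tert-butyldimethylsilyl)oxy]phenyl}prop-2-enoate F5. Stille coupling with (tributylstannyl)methanol (Pd(PPh3)4, dioxane, 80 °C) installs the CH2OH group directly and comes back to the route at 19.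

**Further compounds**
F1 | step 3 | tert-butyl (1R,2S,5S)-5-(2,2-diethoxyethyl)-2-hydroxy-2-({[(2E)-3-(4-hydroxyphenyl)prop-2-enoyl]oxy}methyl)-3-oxocyclopentane-1-carboxylate | CCOC(OCC)C[C@H]1CC(=O)[C@@](O)(COC(=O)/C=C/c2ccc(O)cc2)[C@@H]1C(=O)OC(C)(C)C
F2 | step 3 | tert-butyl (1R,5S)-2-(2,2-diethoxyethyl)-5-hydroxy-5-({[(2E)-3-(4-hydroxyphenyl)prop-2-enoyl]oxy}methyl)-4-oxocyclopent-2-ene-1-carboxylate | CCOC(OCC)CC1=CC(=O)[C@@](O)(COC(=O)/C=C/c2ccc(O)cc2)[C@@H]1C(=O)OC(C)(C)C
F3 | step 6 | S-ethyl (1R,2S,3R,5S)-2-({[(2E)-3-{4-[(tert-butyldimethylsilyl)oxy]phenyl}prop-2-enoyl]oxy}methyl)-5-(2-oxoethyl)-2,3-bis[(triethylsilyl)oxy]cyclopentane-1-carbothioate | O=CC[C@@H]1C[C@@H](O[Si](CC)(CC)CC)[C@@](O[Si](CC)(CC)CC)(COC(=O)/C=C/c2ccc(O[Si](C)(C)C(C)(C)C)cc2)[C@@H]1C(=O)SCC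
F4 | step 6 | {(1S,2R,3S,5R)-2-formyl-3-(2-oxoethyl)-1,5-bis[(triethylsilyl)oxy]cyclopentyl}methyl (2E)-3-{4-[(tert-butyldimethylsilyl)oxy]phenyl}prop-2-enoate | O=CC[C@@H]1C[C@@H](O[Si](CC)(CC)CC)[C@@](O[Si](CC)(CC)CC)(COC(=O)/C=C/c2ccc(O[Si](C)(C)C(C)(C)C)cc2)[C@@H]1C=O
F5 | step 9 | [(1R,4aR,6R,7S,7aR)-4-iodo-1-{[(3S)-3-methylpentanoyl]oxy}-6,7-bis[(triethylsilyl)oxy]-1,4a,5,6,7,7a-hexahydrocyclopenta[c]pyran-7-yl]methyl (2E)-3-{4-[(tert-butyldimethylsilyl)oxy]phenyl}prop-2-enoate | CC[C@H](C)CC(=O)O[C@H]1OC=C(I)[C@@H]2C[C@@H](O[Si](CC)(CC)CC)[C@@](O[Si](CC)(CC)CC)(COC(=O)/C=C/c3ccc(O[Si](C)(C)C(C)(C)C)cc3)[C@H]12
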